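**Plan**

- Numbering: C1, C2, C3 are the carbinol carbons (angelate, acetate, angelate). C4 is the quaternary C–CH3, C5 the CH next to the C6 ketone, C7=C8(CH3) the enone olefin, C9 and C10 the other two cyclobutane CH groups, C11 the CMe2 carbon. β is the face of ring C5–C10 that carries C4.
- Cuts: first the three ester C–O bonds, then the C6 carbonyl is moved back to C7 (C8–H), then C4–C9 of the cyclobutane is cut. After that C3=C4 (metathesis), C1–C2 (alkoxyallylboration) and C10–C11 (Ireland–Claisen) are cut, which leads back to (S)-carvone (C4 to C10 and both of their methyl groups).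
- Enabling feature: in the cyclobutane C4–C5–C10–C9 the fully substituted C4 lies beside oxygen-bearing C3, the pattern left when a C3–C4 epoxide is opened homolytically. C9 becomes an enone β-carbon once the carbonyl stands at C7.
- Forward ring order: six-membered ring (carvone), then seven-membered ring C4–C3–C2–C1–C11–C10–C5 (step 12), then cyclobutane (step 14), then carbonyl shift C7 to C6 and acylation (angelates before acetate).
- Stereochemistry: C5 comes from carvone. C10 is set by suprafacial [3,3] transfer from a C8–O bond placed on the β face. C1 and C2 come from the Ipc2B reagent, C3 from the Shi ketone, and C4 and C9 from the ring geometry.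

Key step: step 14

Remark: C8 of the key-step product is drawn as the epimer expected from kinetic protonation of the enolate; this centre becomes sp2 again in step 15, so either epimer would serve.

**Step 1**
Reactants: 1 (S)-(+)-carvone
Product: 2 (+)-cis-carveol (C7-OH β)
Conditions: NaBH4, CeCl3·7H2O, MeOH, −78 → 0 °C
Reagents that add atoms: none
Why: Luche reduction should give clean 1,2-reduction, and hydride delivery to the carbonyl face opposite the C5 isopropenyl group places the new C7 hydroxyl cis (β) to it.

**Step 2**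
Reactants: 2 (+)-cis-carveol
Product: 3 β-epoxy alcohol (C8–C9 oxirane syn to C7-OH)
Conditions: VO(acac)2 (cat.), t-BuOOH, toluene, 0 °C → rt
Reagents that add atoms: tert-butyl hydroperoxide, CC(C)(C)OO
Why: In this vanadium-catalysed hydroxyl-directed epoxidation the metal-bound C7 alkoxide delivers oxygen to the β face of the adjacent C8=C9 bond, which sets C8 and C9, while the undirected isopropenyl group should stay untouched.

**Step 3**
Reactants: 3 β-epoxy alcohol
Product: 6 all-cis 2-methyl-5-(prop-1-en-2-yl)cyclohex-3-ene-1,2-diol, via hydroxy selenide 4 (not isolated), via selenoxide 5 (not isolated)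
Conditions: PhSeSePh, NaBH4, EtOH, reflux; then THF, 30% H2O2, 0 °C → rt
Reagents that add atoms: none
Why: In this selenide opening and selenoxide syn elimination (epoxide to allylic alcohol transposition) PhSe− attacks the secondary C9 with inversion, C8–O keeps its β configuration, and the selenoxide can only eliminate towards C10 because C8 carries no hydrogen.

**Step 4**
Reactants: 6 all-cis diol
Product: 7 C7 pivalate of 6 (C8-OH free)
Conditions: t-BuCOCl, pyridine, CH2Cl2, 0 °C → rt
Reagents that add atoms: pivaloyl chloride, CC(C)(C)C(=O)Cl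
Why: Sterically selective acylation should esterify the secondary C7 hydroxyl and spare the tertiary C8 hydroxyl, and a pivalate has no α-hydrogen that could be enolised in step 6.

**Step 5**
Reactants: 7 C7 pivalate; 8 isobutyric anhydride
Product: 9 C8 isobutyrate C7 pivalate
Conditions: 8, DMAP, Et3N, CH2Cl2, 40 °C
Reagents that add atoms: isobutyric anhydride (8), CC(C)C(=O)OC(=O)C(C)C
Why: DMAP-catalysed acylation with an anhydride is the standard esterification of tertiary alcohols and avoids the acid that would ionise this tertiary allylic alcohol; no stereocentre changes.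

**Step 6**
Reactants: 9 C8 isobutyrate C7 pivalate
Product: 12 2-methyl-2-[3-methyl-4-(pivaloyloxy)-6-(prop-1-en-2-yl)cyclohex-2-en-1-yl]propanoic acid (all ring substituents β), via silyl ketene acetal 10 (not isolated), via trimethylsilyl ester 11 (not isolated)
Conditions: LiN(iPr)2, THF, −78 °C; Me3SiCl; −78 → 60 °C; aq. HCl work-up
Reagents that add atoms: none
Why: In the Ireland–Claisen rearrangement the ketene acetal hangs on the β-oriented, pseudoaxial C8–O bond, so the suprafacial [3,3] shift forms C10–C11 on the β face (cis to the pseudoequatorial isopropenyl group), builds quaternary C11 without a stereochemical issue because its two methyl groups are alike, and moves the olefin to C8=C9.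

**Step 7**
Reactants: 12 acid
Product: 13 diol (C1 primary alcohol; C7 allylic alcohol β)
Conditions: LiAlH4, THF, 0 °C → reflux; aqueous work-up
Reagents that add atoms: none
Why: Hydride reduction takes the hindered acid to the primary alcohol and cleaves the pivalate in the same operation without touching a stereocentre.

**Step 8**
Reactants: 13 diol
Product: 14 2-methyl-2-[3-methyl-4-oxo-6-(prop-1-en-2-yl)cyclohex-2-en-1-yl]propanal (C5/C10 cis)
Conditions: Dess–Martin periodinane, CH2Cl2, 0 °C → rt
Reagents that add atoms: none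
Why: Dess–Martin oxidation of both alcohols under neutral conditions should give the non-enolisable C1 aldehyde and the C7 enone at once without epimerising the vinylogously acidic C10.

**Step 9**
Reactants: 15 allyl alcohol
Product: 16 allyl methoxymethyl ether
Conditions: CH2(OMe)2, LiBr (cat.), p-TsOH·H2O (cat.), rt
Reagents that add atoms: dimethoxymethane, COCOC
Why: Acid-catalysed acetal exchange with excess dimethoxymethane is a routine way to make methoxymethyl ethers of primary alcohols.

**Step 10**
Reactants: 14 keto aldehyde; 16 allyl methoxymethyl ether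
Product: 19 syn C1-hydroxy C2-methoxymethoxy diene, via allylborane 17 (not isolated), via borinate 18 (not isolated)
Conditions: 16, s-BuLi, THF, −78 °C; (+)-Ipc2BOMe; BF3·OEt2; 14, −78 °C; HOCH2CH2NH2, rt
Reagents that add atoms: allyl methoxymethyl ether (16), C=CCOCOC
Why: In the Brown alkoxyallylboration the Z-γ-alkoxyallylborane reacts through a closed chair transition state to give the syn C1/C2 pair (trans once in the ring), the isopinocampheyl groups derived from (−)-α-pinene select the aldehyde face that gives (S)-C1, and the aldehyde reacts far faster than the enone.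

**Step 11**
Reactants: 19 homoallylic alcohol
Product: 20 C1 tert-butyldimethylsilyl ether of 19
Conditions: TBSOTf, 2,6-lutidine, CH2Cl2, −78 → 0 °C
Reagents that add atoms: tert-butyldimethylsilyl triflate, CC(C)(C)[Si](C)(C)OS(=O)(=O)C(F)(F)F
Why: Silyl triflate silylation reaches even this neopentyl-type alcohol and masks the C1 oxygen, which could otherwise attack C4 of the later epoxide across the ring.

**Step 12**
Reactants: 20 silyl ether
Product: 21 cis-fused bicyclo[5.4.0]undecadienone (C3=C4 olefin; C7 enone)
Conditions: second-generation Grubbs catalyst (10 mol %), 1,4-benzoquinone (cat.), toluene (2 mM), 80 °C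
Reagents that add atoms: none
Why: Ring-closing metathesis should load the catalyst on the monosubstituted C3 vinyl group and close onto the cis-disposed isopropenyl group, helped by the gem-dimethyl group at C11, while the α-methyl enone olefin is too hindered and electron-poor to take part.

**Step 13**
Reactants: 21 bicyclic dienone
Product: 22 C3–C4 epoxide (oxirane O on the side of H5 and H10; syn to C2–O)
Conditions: D-fructose-derived Shi ketone (0.3 equiv), 2KHSO5·KHSO4·K2SO4, K2CO3, Bu4NHSO4, MeCN–CH2(OMe)2–aq. Na2B4O7 buffer, 0 °C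
Reagents that add atoms: potassium peroxymonosulfate, [K+].[O-]S(=O)(=O)OO
Why: In the Shi epoxidation the chiral dioxirane attacks only the electron-rich trisubstituted C3=C4 bond, and the spiro transition-state model for this ketone predicts oxygen transfer to the convex face of the cis-fused bicycle (syn to C2–O), which the fold of the rings also leaves open; this sets C3.

**Step 14**
Reactants: 22 epoxy enone
Product: 24 tricyclic C7 ketone (C3-OH free; C1-OTBS; C2-OMOM), via titanium alkoxide enolate 23 (not isolated)
Conditions: Cp2TiCl2 (3 equiv), Zn dust, THF, rt (gives Cp2TiCl); added slowly to 22 in THF (5 mM), rt; 1 M HCl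
Reagents that add atoms: none
Why: Single-electron transfer from Cp2TiCl (trivalent titanium) to the epoxide breaks the C4–O bond, because this gives the tertiary rather than the secondary radical, and leaves C3–O–Ti with its configuration intact. The C4 radical adds to the enone β-carbon C9 in a 4-exo-trig closure of ring C4–C5–C10–C9, and a second Cp2TiCl reduces the C8 α-keto radical to an enolate of tetravalent titanium, which removes the otherwise reversible closure from equilibrium. The closest known reaction is the titanocene-mediated reductive 4-exo cyclisation of epoxides onto α,β-unsaturated carbonyl groups, in particular of side-chain epoxides of 5-alkenylcyclohexenones to bicyclo[3.1.1]heptan-3-ones. C4 and C9 have no freedom, since C4 hangs on the β face of C5 and is tied through C3–C2–C1–C11 to the β face of C10, so the bond can form only on the β face of C9 and the C4 methyl group must turn outward. C8 is set when the enolate is protonated from the side of the C10–H bridge, away from the C4 methyl group, and is erased in step 15. The step needs ring closure to outrun hydrogen loss or reduction of the radical, which is favoured because the cis fusion with bulky C11 equatorial holds the C5–C4 bond axial over C9 and slow addition keeps the Cp2TiCl concentration low.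

**Step 15**
Reactants: 24 tricyclic ketone
Product: 25 diosphenol (C6 ketone; C7 enol; C7=C8)
Conditions: SeO2, 1,4-dioxane, 90 °C
Reagents that add atoms: selenium dioxide, O=[Se]=O
Why: Riley oxidation converts the only α-methylene (C6) of the ketone into a carbonyl group, and the 1,2-dione can enolise only towards C8 because C5 is a bridgehead, so a single diosphenol should result.

**Step 16**
Reactants: 25 diosphenol
Product: 26 C7 enol triflate
Conditions: PhNTf2, Et3N, DMAP (cat.), CH2Cl2, 0 °C → rt
Reagents that add atoms: N-phenylbis(trifluoromethanesulfonimide), FC(F)(F)S(=O)(=O)N(c1ccccc1)S(=O)(=O)C(F)(F)F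
Why: In this O-sulfonylation of an acidic enol under amine base the reagent should triflate only the phenol-like diosphenol hydroxyl and leave the hindered secondary C3 alcohol alone.

**Step 17**
Reactants: 26 enol triflate
Product: 27 C6 enone (C7=C8; C3-OH free; C1-OTBS; C2-OMOM)
Conditions: Pd(OAc)2 (5 mol %), PPh3, HCO2H, Et3N, DMF, 60 °C
Reagents that add atoms: none
Why: Palladium-catalysed formate hydrogenolysis of an enol triflate (oxidative addition to zerovalent palladium, formate exchange, loss of CO2, reductive elimination) replaces OTf by H and completes the carbonyl shift from C7 to C6 with the olefin fixed at C7=C8.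

**Step 18**
Reactants: 27 enone
Product: 28 C1,C3-diol (C2-OMOM)
Conditions: HF·pyridine, THF, 0 °C → rt
Reagents that add atoms: none
Why: Fluoride-driven desilylation under mildly acidic conditions frees C1-OH and leaves the acetal at C2 and the enone unchanged.

**Step 19**
Reactants: 28 diol; 29 angelic acid
Product: 31 C1,C3-bis(angelate) C2-MOM ether, via mixed anhydride 30 (not isolated)
Conditions: 29, 2,4,6-Cl3C6H2COCl, Et3N, toluene, rt; then 28, 80 °C
Reagents that add atoms: angelic acid (29), C/C=C(/C)C(=O)O
Why: Yamaguchi-type mixed-anhydride esterification without a nucleophilic catalyst is the established way to transfer an angeloyl group without Z to E isomerisation, both free alcohols take the same acyl group, and the ether at C2 cannot migrate.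

**Step 20**
Reactants: 31 bis(angelate)
Product: 33 C2 alcohol, via bromomethyl ether 32 (not isolated)
Conditions: Me2BBr, CH2Cl2, −78 °C; aq. NaHCO3–THF
Reagents that add atoms: none
Why: Boron-halide cleavage of the acetal gives at low temperature a bromomethyl ether that hydrolyses on basic work-up, conditions under which esters, the enone and the Z olefins should survive and acyl migration should be slow.

**Step 21**
Reactants: 33 C2 alcohol
Product: 34 target CNP0335415.1
Conditions: Ac2O, pyridine, DMAP (cat.), CH2Cl2, 0 °C → rt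
Reagents that add atoms: acetic anhydride, CC(=O)OC(C)=O
Why: Standard acetylation of the least hindered carbinol is placed last so that an acetate never stands beside a free hydroxyl group.

**Compound list**

1 | (S)-(+)-carvone | CC1=CC[C@@H](CC1=O)C(C)=C | starting material
2 | (+)-cis-carveol, (1S,5S)-2-methyl-5-(prop-1-en-2-yl)cyclohex-2-en-1-ol | CC1=CC[C@@H](C[C@@H]1O)C(C)=C | intermediate
3 | C8–C9 β-epoxide of 2 (oxirane O, C7-OH and isopropenyl on one face) | C[C@@]12O[C@@H]1C[C@@H](C[C@@H]2O)C(C)=C | intermediate
4 | hydroxy selenide (C9-SePh α; C8-OH and C7-OH β) | C[C@@]1(O)[C@@H]([Se]c2ccccc2)C[C@@H](C[C@@H]1O)C(C)=C | intermediate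
5 | selenoxide of 4 | C[C@@]1(O)[C@@H]([Se](=O)c2ccccc2)C[C@@H](C[C@@H]1O)C(C)=C | intermediate
6 | all-cis 2-methyl-5-(prop-1-en-2-yl)cyclohex-3-ene-1,2-diol (C7-OH, C8-OH, isopropenyl β; C9=C10) | C[C@@]1(O)C=C[C@@H](C[C@@H]1O)C(C)=C | intermediate
7 | C7 pivalate of 6 | C[C@@]1(O)C=C[C@@H](C[C@@H]1OC(=O)C(C)(C)C)C(C)=C | intermediate
8 | isobutyric anhydride | CC(C)C(=O)OC(=O)C(C)C | starting material
9 | C8 isobutyrate C7 pivalate of 6 | C[C@@]1(OC(=O)C(C)C)C=C[C@@H](C[C@@H]1OC(=O)C(C)(C)C)C(C)=C | intermediate
10 | trimethylsilyl ketene acetal of 9 | C[C@@]1(OC(O[Si](C)(C)C)=C(C)C)C=C[C@@H](C[C@@H]1OC(=O)C(C)(C)C)C(C)=C | intermediate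
11 | trimethylsilyl ester of 12 | CC1=C[C@@H]([C@@H](C[C@@H]1OC(=O)C(C)(C)C)C(C)=C)C(C)(C)C(=O)O[Si](C)(C)C | intermediate
12 | 2-methyl-2-[3-methyl-4-(pivaloyloxy)-6-(prop-1-en-2-yl)cyclohex-2-en-1-yl]propanoic acid, substituents at C10, C5, C7 all β | CC1=C[C@@H]([C@@H](C[C@@H]1OC(=O)C(C)(C)C)C(C)=C)C(C)(C)C(=O)O | intermediate
13 | diol: C1 primary alcohol, C7 allylic alcohol (β) | CC1=C[C@@H]([C@@H](C[C@@H]1O)C(C)=C)C(C)(C)CO | intermediate
14 | 2-methyl-2-[3-methyl-4-oxo-6-(prop-1-en-2-yl)cyclohex-2-en-1-yl]propanal, C5/C10 cis | CC1=C[C@@H]([C@@H](CC1=O)C(C)=C)C(C)(C)C=O | intermediate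
15 | allyl alcohol | C=CCO | starting material
16 | allyl methoxymethyl ether | C=CCOCOC | intermediate
17 | [(Z)-3-(methoxymethoxy)allyl]bis(isopinocampheyl)borane, Ipc from (−)-α-pinene | COCO/C=C\CB([C@H]1C[C@H]2C[C@@H]([C@@H]1C)C2(C)C)[C@H]1C[C@H]2C[C@@H]([C@@H]1C)C2(C)C | intermediate
18 | bis(isopinocampheyl)borinate of 19 | CC1=C[C@@H]([C@@H](CC1=O)C(C)=C)C(C)(C)[C@H](OB([C@H]1C[C@H]2C[C@@H]([C@@H]1C)C2(C)C)[C@H]1C[C@H]2C[C@@H]([C@@H]1C)C2(C)C)[C@@H](OCOC)C=C | intermediate
19 | adduct with (S)-C1-OH and syn C2-OMOM, C3 vinyl | CC1=C[C@@H]([C@@H](CC1=O)C(C)=C)C(C)(C)[C@H](O)[C@@H](OCOC)C=C | intermediate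
20 | C1 TBS ether of 19 | CC1=C[C@@H]([C@@H](CC1=O)C(C)=C)C(C)(C)[C@H](O[Si](C)(C)C(C)(C)C)[C@@H](OCOC)C=C | intermediate
21 | cis-fused bicyclo[5.4.0]undecadienone: C3=C4(CH3), C7 enone, C1-OTBS on the side of C6/C9, C2-OMOM on the side of H5/H10 | CC(C)(C)[Si](C)(C)O[C@@H]1[C@@H](OCOC)C=C(C)[C@@H]2CC(=O)C(C)=C[C@@H]2C1(C)C | intermediate
22 | C3–C4 epoxide of 21, oxirane O syn to C2–O (key-step precursor) | CC(C)(C)[Si](C)(C)O[C@@H]1[C@@H](OCOC)[C@H]2O[C@@]2(C)[C@@H]3CC(=O)C(C)=C[C@@H]3C1(C)C | intermediate
23 | bis(chlorotitanocene) C3 alkoxide C7 enolate | CC(C)(C)[Si](C)(C)O[C@@H]1[C@@H](OCOC)[C@@H]([O-])[C@@]2(C)[C@@H]3CC([O-])=C(C)[C@H]2[C@@H]3C1(C)C.[Cl-].[Cl-].[Ti+4].[Ti+4].[cH-]1cccc1.[cH-]1cccc1.[cH-]1cccc1.[cH-]1cccc1 | intermediate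
24 | tricyclic C7 ketone with C3-OH, C4–C9 bond, C8-CH3 on the side of C4 (key-step product) | CC(C)(C)[Si](C)(C)O[C@@H]1[C@@H](OCOC)[C@@H](O)[C@@]2(C)[C@@H]3CC(=O)[C@H](C)[C@H]2[C@@H]3C1(C)C | intermediate
25 | diosphenol: C6 ketone, C7-OH enol, C7=C8 | CC(C)(C)[Si](C)(C)O[C@@H]1[C@@H](OCOC)[C@@H](O)[C@@]2(C)[C@@H]3C(=O)C(O)=C(C)[C@H]2[C@@H]3C1(C)C | intermediate
26 | C7 enol triflate of 25 | CC(C)(C)[Si](C)(C)O[C@@H]1[C@@H](OCOC)[C@@H](O)[C@@]2(C)[C@@H]3C(=O)C(OS(=O)(=O)C(F)(F)F)=C(C)[C@H]2[C@@H]3C1(C)C | intermediate
27 | C6 enone with C1-OTBS, C2-OMOM, C3-OH | CC(C)(C)[Si](C)(C)O[C@@H]1[C@@H](OCOC)[C@@H](O)[C@@]2(C)[C@@H]3C(=O)C=C(C)[C@H]2[C@@H]3C1(C)C | intermediate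
28 | C1,C3-diol, C2-OMOM | O[C@@H]1[C@@H](OCOC)[C@@H](O)[C@@]2(C)[C@@H]3C(=O)C=C(C)[C@H]2[C@@H]3C1(C)C | intermediate
29 | angelic acid, (Z)-2-methylbut-2-enoic acid | C/C=C(/C)C(=O)O | starting material
30 | angelic 2,4,6-trichlorobenzoic anhydride | C/C=C(/C)C(=O)OC(=O)c1c(Cl)cc(Cl)cc1Cl | intermediate
31 | C1,C3-bis(angelate), C2-OMOM | C/C=C(/C)C(=O)O[C@@H]1[C@@H](OCOC)[C@@H](OC(=O)/C(C)=C\C)[C@@]2(C)[C@@H]3C(=O)C=C(C)[C@H]2[C@@H]3C1(C)C | intermediate
32 | C2 bromomethyl ether of 33 | C/C=C(/C)C(=O)O[C@@H]1[C@@H](OCBr)[C@@H](OC(=O)/C(C)=C\C)[C@@]2(C)[C@@H]3C(=O)C=C(C)[C@H]2[C@@H]3C1(C)C | intermediate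
33 | C1,C3-bis(angelate), C2-OH | C/C=C(/C)C(=O)O[C@@H]1[C@@H](O)[C@@H](OC(=O)/C(C)=C\C)[C@@]2(C)[C@@H]3C(=O)C=C(C)[C@H]2[C@@H]3C1(C)C | intermediate
34 | CNP0335415.1 | C/C=C(/C)C(=O)O[C@@H]1[C@@H](OC(C)=O)[C@@H](OC(=O)/C(C)=C\C)[C@@]2(C)[C@@H]3C(=O)C=C(C)[C@H]2[C@@H]3C1(C)C | target

**Step count**

The route has 21 steps in total. The longest linear sequence is 20 steps (1 to 34); step 9 is a one-step side branch.

**Steps most likely to fail**

Step 14. Hydrogen loss from, or reduction of, the tertiary C4 radical by excess titanium reagent may outrun the strained four-membered closure. Lewis-acid rearrangement of the epoxide is a second threat. The fallback sets out from 22 and generates the same radical without titanium. Diethylaluminium 2,2,6,6-tetramethylpiperidide (toluene, 0 °C) isomerises the epoxide to the exocyclic allylic alcohol F1 (C3-OH retained, C4=CH2). Fe(acac)3 with PhSiH3 in EtOH at 60 °C then transfers a hydrogen atom to the terminal CH2, which recreates the C4 methyl group and the C4 radical. Conjugate addition to C9 and reduction of the α-keto radical bring the route back at 24.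

Step 13. Oxygen transfer may be slow at the hindered olefin, and the allylic C2 ether may erode the facial selectivity. The fallback sets out from 21 and replaces reagent control by substrate direction. Me2BBr (CH2Cl2, −78 °C) frees the allylic alcohol F2. VO(acac)2 with t-BuOOH delivers oxygen syn to the C2 hydroxyl, as is usual for cycloheptenols, to give the epoxy alcohol F3. MOMCl with iPr2NEt restores the ether, and the route is rejoined at 22.

Step 19. Acylation of the two neopentyl-type alcohols may stay incomplete, and long heating may isomerise the angeloyl unit from Z to E. The fallback sets out from 28 and builds the Z olefin after the ester bond. 2-[Bis(2,2,2-trifluoroethoxy)phosphoryl]propanoic acid is attached with EDC and DMAP, where forcing conditions carry no isomerisation risk, to give the bis(phosphonopropionate) F4. Still–Gennari olefination (KN(SiMe3)2, 18-crown-6, THF, −78 °C, acetaldehyde) then forms both Z-2-methylbut-2-enoates, and the route is rejoined at 31.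

**Further compounds**

F1 | step 14 | exocyclic allylic alcohol (C3-OH, C4=CH2) | CC(C)(C)[Si](C)(C)O[C@@H]1[C@@H](OCOC)[C@@H](O)C(=C)[C@@H]2CC(=O)C(C)=C[C@@H]2C1(C)C
F2 | step 13 | allylic alcohol (C2-OH, C3=C4) | CC(C)(C)[Si](C)(C)O[C@@H]1[C@@H](O)C=C(C)[C@@H]2CC(=O)C(C)=C[C@@H]2C1(C)C
F3 | step 13 | epoxy alcohol (C2-OH syn to C3–C4 oxirane) | CC(C)(C)[Si](C)(C)O[C@@H]1[C@@H](O)[C@H]2O[C@@]2(C)[C@@H]3CC(=O)C(C)=C[C@@H]3C1(C)C
F4 | step 19 | C1,C3-bis{2-[bis(2,2,2-trifluoroethoxy)phosphoryl]propanoate} of 28 | CC(C(=O)O[C@@H]1[C@@H](OCOC)[C@@H](OC(=O)C(C)P(=O)(OCC(F)(F)F)OCC(F)(F)F)[C@@]2(C)[C@@H]3C(=O)C=C(C)[C@H]2[C@@H]3C1(C)C)P(=O)(OCC(F)(F)F)OCC(F)(F)F
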